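**Plan**

- Numbering: ring A is the sulfated ring (position 1 O‑sulfate, position 2 the oxygen to ring B, positions 3 and 5 Br, positions 4 and 6 H). Ring B is the central ring (two ether oxygens on adjacent carbons, then three Br, then one H). Ring C is the 2,4‑dibromophenyl ring.
- Retrosynthetic cuts, in order: the S–O bond; the C–O bond at position 1 of ring A (back to C–B); the 2,3 and 1,6 bonds of ring A (pyrone [4+2], then loss of CO2); the alkyne back to the ring‑B phenol; the aryl–O bond between rings B and C (iodonium O‑arylation); two C–Br bonds of ring B.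
- Enabling feature: positions 3(Br)–4(H)–5(Br)–6(H) of ring A are the C3–C6 diene of 3,5‑dibromo‑2‑pyrone. The remaining edge, positions 2 and 1, is a two‑carbon alkyne that already carries the ether oxygen to ring B on one carbon and boron (the later sulfate‑oxygen site) on the other.
- Forward: ring B is brominated, joined to ring C by O‑arylation and demethylated at the oxygen that will link rings A and B. This oxygen is vinylated, the vinyl ether is brominated and dehydrobrominated twice, and the alkyne is C‑borylated. Ring A is then grown on the oxygen in one step, the C–B bond is oxidised and the phenol is sulfated.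
- Stereochemistry: the target is achiral, so only regiochemistry is controlled. It comes from directing effects in the brominations and from the matched polarisation of alkyne and pyrone in the cycloaddition.

Key step: step 10

Remark: the target is drawn as the free aryl hydrogen sulfate. It is delivered in this form by cold H+ ion exchange of the pyridinium salt formed first. No enantiomer has to be chosen.

**Route**

Step 1
Reactants: 1 coumalic acid
Product: 2 3,5‑dibromo‑2H‑pyran‑2‑one
Conditions: NBS (2.5 equiv), LiOAc (cat.), MeCN/H2O 9:1, rt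
Reagents that add atoms: N‑bromosuccinimide, O=C1CCC(=O)N1Br
Why: Electrophilic bromination at C3 together with ipso bromodecarboxylation at C5 (Hunsdiecker‑type halodecarboxylation) is the known one‑step conversion of coumalic acid into the 3,5‑dibromopyrone.

Step 2
Reactants: 3 5‑bromo‑2‑methoxyphenol
Product: 4 2,3,4‑tribromo‑6‑methoxyphenol
Conditions: Br2 (2.1 equiv), AcOH, rt
Reagents that add atoms: bromine, BrBr
Why: In this electrophilic aromatic bromination the free OH directs to its para and ortho positions, both also ortho to the bromine already present, while the only other open site (ortho to OMe, meta to OH) is the least activated and should stay as C–H.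

Step 3
Reactants: 5 2,4‑dibromo‑1‑iodobenzene; 6 1,3,5‑trimethoxybenzene
Product: 8 (2,4‑dibromophenyl)(2,4,6‑trimethoxyphenyl)iodonium 4‑methylbenzenesulfonate, via 2,4‑dibromo‑1‑[hydroxy(tosyloxy)iodo]benzene 7 (not isolated)
Conditions: mCPBA, TsOH·H2O, MeCN, 77 °C; then 6, 77 °C → rt; Et2O trituration
Reagents that add atoms: p‑toluenesulfonic acid monohydrate, Cc1ccc(cc1)S(=O)(=O)O.O
Why: Oxidation of the aryl iodide to the hydroxy(tosyloxy)iodoarene followed by electrophilic aromatic substitution on trimethoxybenzene is the standard one‑pot synthesis of aryl(trimethoxyphenyl)iodonium tosylates and tolerates ortho‑substituted, halogenated aryl iodides.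

Step 4
Reactants: 4 2,3,4‑tribromo‑6‑methoxyphenol; 8 (2,4‑dibromophenyl)(2,4,6‑trimethoxyphenyl)iodonium 4‑methylbenzenesulfonate
Product: 9 1,2,3‑tribromo‑4‑(2,4‑dibromophenoxy)‑5‑methoxybenzene
Conditions: K2CO3, MeCN, 60 °C
Reagents that add atoms: none
Why: Metal‑free O‑arylation of the phenoxide by ligand coupling at iodine(III) should transfer the 2,4‑dibromophenyl group, because the electron‑rich trimethoxyphenyl group is a non‑transferred dummy ligand; the method makes hindered polybrominated diaryl ethers without touching C–Br bonds.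

Step 5
Reactants: 9 1,2,3‑tribromo‑4‑(2,4‑dibromophenoxy)‑5‑methoxybenzene
Product: 11 3,4,5‑tribromo‑2‑(2,4‑dibromophenoxy)phenol, via dibromo[3,4,5‑tribromo‑2‑(2,4‑dibromophenoxy)phenoxy]borane 10 (not isolated)
Conditions: BBr3, CH2Cl2, −78 °C → rt; then H2O
Reagents that add atoms: none
Why: BBr3 cleavage of an aryl methyl ether (Lewis adduct, then SN2 attack of bromide on the methyl group) leaves diaryl ethers and aryl bromides intact and is the standard demethylation of methoxylated polybromodiphenyl ethers.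

Step 6
Reactants: 11 3,4,5‑tribromo‑2‑(2,4‑dibromophenoxy)phenol
Product: 12 1,2,3‑tribromo‑4‑(2,4‑dibromophenoxy)‑5‑(ethenyloxy)benzene
Conditions: 2,4,6‑trivinylcyclotriboroxane·pyridine, Cu(OAc)2, pyridine, CH2Cl2, rt, dry air
Reagents that add atoms: 2,4,6‑trivinylcyclotriboroxane–pyridine complex, C=CB1OB(C=C)OB(C=C)O1.c1ccncc1
Why: Copper‑mediated oxidative O‑vinylation of a phenol with a vinylboron reagent (Chan–Lam coupling) runs at room temperature with a weak base and air as terminal oxidant, so the C–Br bonds and the diaryl ether are not at risk.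

Step 7
Reactants: 12 1,2,3‑tribromo‑4‑(2,4‑dibromophenoxy)‑5‑(ethenyloxy)benzene
Product: 14 1,2,3‑tribromo‑5‑{[(Z)‑2‑bromoethenyl]oxy}‑4‑(2,4‑dibromophenoxy)benzene, via racemic 1,2,3‑tribromo‑5‑(1,2‑dibromoethoxy)‑4‑(2,4‑dibromophenoxy)benzene 13 (not isolated)
Conditions: Br2 (1.0 equiv), CH2Cl2, −78 °C; then Et3N, −78 °C → rt
Reagents that add atoms: bromine, BrBr
Why: Anti addition of bromine to the enol ether double bond (the three deactivated rings do not compete) and amine‑induced loss of HBr with the labile α‑bromo ether bromide as leaving group is the classical route from vinyl ethers to 2‑bromovinyl ethers and should give mainly the Z isomer, whose vinylic H and Br are anti as step 8 requires.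

Step 8
Reactants: 14 1,2,3‑tribromo‑5‑{[(Z)‑2‑bromoethenyl]oxy}‑4‑(2,4‑dibromophenoxy)benzene
Product: 15 1,2,3‑tribromo‑4‑(2,4‑dibromophenoxy)‑5‑(ethynyloxy)benzene
Conditions: t‑BuOK (1.5 equiv), THF, −40 → 0 °C; cold pH 7 buffer; used without storage
Reagents that add atoms: none
Why: Bimolecular anti dehydrobromination of the Z‑bromovinyl ether with a hindered alkoxide is the classical entry to aryloxyacetylenes; unlike alkyllithiums or lithium dialkylamides, an alkoxide at or below 0 °C should neither exchange the five aryl bromides nor metalate the ring C–H bonds.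

Step 9
Reactants: 15 1,2,3‑tribromo‑4‑(2,4‑dibromophenoxy)‑5‑(ethynyloxy)benzene; 16 2‑isopropoxy‑4,4,5,5‑tetramethyl‑1,3,2‑dioxaborolane
Product: 19 2‑{[3,4,5‑tribromo‑2‑(2,4‑dibromophenoxy)phenoxy]ethynyl}‑4,4,5,5‑tetramethyl‑1,3,2‑dioxaborolane, via lithium [3,4,5‑tribromo‑2‑(2,4‑dibromophenoxy)phenoxy]ethynide 17 (not isolated), via lithium isopropoxy(pinacolato){[3,4,5‑tribromo‑2‑(2,4‑dibromophenoxy)phenoxy]ethynyl}borate 18 (not isolated)
Conditions: LiHMDS (1.05 equiv), THF, −78 °C; then 16, −78 °C; then HCl·Et2O (1.0 equiv), −78 °C → rt; filtration under Ar, used crude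
Reagents that add atoms: none
Why: Deprotonation of the sp C–H with LiHMDS (too weak and too hindered to exchange aryl bromides or metalate the bromoarenes at −78 °C), trapping of the acetylide with the isopropoxy boronate and removal of isopropoxide from the ate complex with one equivalent of anhydrous HCl is the standard alkynyllithium–borate route to alkynyl pinacol boronates.

Step 10
Reactants: 19 2‑{[3,4,5‑tribromo‑2‑(2,4‑dibromophenoxy)phenoxy]ethynyl}‑4,4,5,5‑tetramethyl‑1,3,2‑dioxaborolane; 2 3,5‑dibromo‑2H‑pyran‑2‑one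
Product: 21 2‑{3,5‑dibromo‑2‑[3,4,5‑tribromo‑2‑(2,4‑dibromophenoxy)phenoxy]phenyl}‑4,4,5,5‑tetramethyl‑1,3,2‑dioxaborolane, via racemic 4,7‑dibromo‑5‑[3,4,5‑tribromo‑2‑(2,4‑dibromophenoxy)phenoxy]‑6‑(4,4,5,5‑tetramethyl‑1,3,2‑dioxaborolan‑2‑yl)‑2‑oxabicyclo[2.2.2]octa‑5,7‑dien‑3‑one 20 (not isolated)
Conditions: 2 (1.5 equiv), PhMe, 110 °C, sealed tube, Ar, strictly anhydrous
Reagents that add atoms: none
Why: The alkyne of 19 is push–pull polarised (the aryloxy oxygen donates into the π system and the charge is taken up at the carbon bearing boron), so this carbon bonds to the electrophilic C6 of pyrone 2 and the oxygen‑bearing carbon bonds to C3 in a concerted but asynchronous, suprafacial–suprafacial [4+2] cycloaddition that forms the 1,6 and 2,3 bonds of ring A. The closest known reactions are the cycloaddition–decarboxylation of 2‑pyrones with alkynyl boronates to aryl boronates and the inverse‑demand cycloadditions of 3,5‑dibromo‑2‑pyrone and other 2‑pyrones with enol and ynol ethers, which place the oxygen‑bearing carbon at C3 as required here. Ring A closes by this [4+2] mode as the carbocyclic six‑membered ring of the bridged lactone 20, and a thermal retro‑[4+2] expels CO2 to give the arene directly, with no elimination step in which the aryloxide could leave. The two bridgehead centres of racemic 20 vanish on aromatisation, so no stereocentre has to be controlled. The step needs regioselectivity (the ether oxygen next to the brominated position 3 of ring A, boron next to the C–H at position 6), secured by the matched polarisation of both partners and by the unhindered C6–H terminus accepting the bulky boronate carbon, and chemoselectivity over seven C–Br bonds, secured by neutral, metal‑free heating; an aryl ynol ether also has no β‑hydrogen for retro‑ene loss of ketene.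

Step 11
Reactants: 21 2‑{3,5‑dibromo‑2‑[3,4,5‑tribromo‑2‑(2,4‑dibromophenoxy)phenoxy]phenyl}‑4,4,5,5‑tetramethyl‑1,3,2‑dioxaborolane
Product: 22 3,5‑dibromo‑2‑[3,4,5‑tribromo‑2‑(2,4‑dibromophenoxy)phenoxy]phenol
Conditions: NaBO3·4H2O, THF/H2O 1:1, rt
Reagents that add atoms: sodium perborate (tetrahydrate, water of hydration omitted), [Na+].[O-]OB=O
Why: Addition of the peroxide to boron and 1,2‑aryl migration from boron to oxygen (C–B oxidation) should give the phenol at room temperature and mild pH, under which aryl bromides and diaryl ethers are inert and base‑induced aryl migration between the two oxygens (Smiles rearrangement) is not expected.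

Step 12
Reactants: 22 3,5‑dibromo‑2‑[3,4,5‑tribromo‑2‑(2,4‑dibromophenoxy)phenoxy]phenol
Product: 24 3,5‑dibromo‑2‑[3,4,5‑tribromo‑2‑(2,4‑dibromophenoxy)phenoxy]phenyl hydrogen sulfate, via pyridinium 3,5‑dibromo‑2‑[3,4,5‑tribromo‑2‑(2,4‑dibromophenoxy)phenoxy]phenyl sulfate 23 (not isolated)
Conditions: SO3·pyridine (5 equiv), pyridine, rt → 45 °C; then Dowex 50W (H+ form), MeOH/H2O, 0 °C; lyophilise, store cold
Reagents that add atoms: sulfur trioxide–pyridine complex, [O-]S(=O)(=O)[n+]1ccccc1
Why: O‑Sulfation of a phenol with the sulfur trioxide–pyridine complex (sulfonyl transfer to the phenol oxygen) is the standard preparation of aryl sulfates, and cation exchange on an H+ resin should release the free hydrogen sulfate.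

**Compound list**

1 | coumalic acid (2‑oxo‑2H‑pyran‑5‑carboxylic acid) | O=C(O)c1ccc(=O)oc1 | starting material
2 | 3,5‑dibromo‑2H‑pyran‑2‑one | O=c1occ(Br)cc1Br | intermediate
3 | 5‑bromo‑2‑methoxyphenol | COc1ccc(Br)cc1O | starting material
4 | 2,3,4‑tribromo‑6‑methoxyphenol | COc1cc(Br)c(Br)c(Br)c1O | intermediate
5 | 2,4‑dibromo‑1‑iodobenzene | Ic1ccc(Br)cc1Br | starting material
6 | 1,3,5‑trimethoxybenzene | COc1cc(OC)cc(OC)c1 | starting material
7 | 2,4‑dibromo‑1‑[hydroxy(tosyloxy)iodo]benzene | Cc1ccc(cc1)S(=O)(=O)OI(O)c1ccc(Br)cc1Br | intermediate (not isolated)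
8 | (2,4‑dibromophenyl)(2,4,6‑trimethoxyphenyl)iodonium 4‑methylbenzenesulfonate | COc1cc(OC)c([I+]c2ccc(Br)cc2Br)c(OC)c1.Cc1ccc(cc1)S(=O)(=O)[O-] | intermediate
9 | 1,2,3‑tribromo‑4‑(2,4‑dibromophenoxy)‑5‑methoxybenzene | COc1cc(Br)c(Br)c(Br)c1Oc1ccc(Br)cc1Br | intermediate
10 | dibromo[3,4,5‑tribromo‑2‑(2,4‑dibromophenoxy)phenoxy]borane | BrB(Br)Oc1cc(Br)c(Br)c(Br)c1Oc1ccc(Br)cc1Br | intermediate (not isolated)
11 | 3,4,5‑tribromo‑2‑(2,4‑dibromophenoxy)phenol | Oc1cc(Br)c(Br)c(Br)c1Oc1ccc(Br)cc1Br | intermediate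
12 | 1,2,3‑tribromo‑4‑(2,4‑dibromophenoxy)‑5‑(ethenyloxy)benzene | C=COc1cc(Br)c(Br)c(Br)c1Oc1ccc(Br)cc1Br | intermediate
13 | 1,2,3‑tribromo‑5‑(1,2‑dibromoethoxy)‑4‑(2,4‑dibromophenoxy)benzene, racemic | BrCC(Br)Oc1cc(Br)c(Br)c(Br)c1Oc1ccc(Br)cc1Br | intermediate (not isolated)
14 | 1,2,3‑tribromo‑5‑{[(Z)‑2‑bromoethenyl]oxy}‑4‑(2,4‑dibromophenoxy)benzene | Br/C=C\Oc1cc(Br)c(Br)c(Br)c1Oc1ccc(Br)cc1Br | intermediate
15 | 1,2,3‑tribromo‑4‑(2,4‑dibromophenoxy)‑5‑(ethynyloxy)benzene | C#COc1cc(Br)c(Br)c(Br)c1Oc1ccc(Br)cc1Br | intermediate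
16 | 2‑isopropoxy‑4,4,5,5‑tetramethyl‑1,3,2‑dioxaborolane | CC(C)OB1OC(C)(C)C(C)(C)O1 | starting material
17 | lithium [3,4,5‑tribromo‑2‑(2,4‑dibromophenoxy)phenoxy]ethynide | [Li]C#COc1cc(Br)c(Br)c(Br)c1Oc1ccc(Br)cc1Br | intermediate (not isolated)
18 | lithium isopropoxy(pinacolato){[3,4,5‑tribromo‑2‑(2,4‑dibromophenoxy)phenoxy]ethynyl}borate | [Li+].CC(C)O[B-]1(C#COc2cc(Br)c(Br)c(Br)c2Oc2ccc(Br)cc2Br)OC(C)(C)C(C)(C)O1 | intermediate (not isolated)
19 | 2‑{[3,4,5‑tribromo‑2‑(2,4‑dibromophenoxy)phenoxy]ethynyl}‑4,4,5,5‑tetramethyl‑1,3,2‑dioxaborolane | CC1(C)OB(C#COc2cc(Br)c(Br)c(Br)c2Oc2ccc(Br)cc2Br)OC1(C)C | intermediate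
20 | 4,7‑dibromo‑5‑[3,4,5‑tribromo‑2‑(2,4‑dibromophenoxy)phenoxy]‑6‑(4,4,5,5‑tetramethyl‑1,3,2‑dioxaborolan‑2‑yl)‑2‑oxabicyclo[2.2.2]octa‑5,7‑dien‑3‑one, racemic | O=C1OC2C(Br)=CC1(Br)C(Oc3cc(Br)c(Br)c(Br)c3Oc3ccc(Br)cc3Br)=C2B4OC(C)(C)C(C)(C)O4 | intermediate (not isolated)
21 | 2‑{3,5‑dibromo‑2‑[3,4,5‑tribromo‑2‑(2,4‑dibromophenoxy)phenoxy]phenyl}‑4,4,5,5‑tetramethyl‑1,3,2‑dioxaborolane | CC1(C)OB(OC1(C)C)c1cc(Br)cc(Br)c1Oc1cc(Br)c(Br)c(Br)c1Oc1ccc(Br)cc1Br | intermediate
22 | 3,5‑dibromo‑2‑[3,4,5‑tribromo‑2‑(2,4‑dibromophenoxy)phenoxy]phenol | Oc1cc(Br)cc(Br)c1Oc1cc(Br)c(Br)c(Br)c1Oc1ccc(Br)cc1Br | intermediate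
23 | pyridinium 3,5‑dibromo‑2‑[3,4,5‑tribromo‑2‑(2,4‑dibromophenoxy)phenoxy]phenyl sulfate | [O-]S(=O)(=O)Oc1cc(Br)cc(Br)c1Oc1cc(Br)c(Br)c(Br)c1Oc1ccc(Br)cc1Br.c1cc[nH+]cc1 | intermediate (not isolated)
24 | 3,5‑dibromo‑2‑[3,4,5‑tribromo‑2‑(2,4‑dibromophenoxy)phenoxy]phenyl hydrogen sulfate (bromoiesol A sulfate; achiral) | O=S(=O)(O)Oc1cc(Br)cc(Br)c1Oc1cc(Br)c(Br)c(Br)c1Oc1ccc(Br)cc1Br | target

**Step count**

Total: 12 steps. Longest linear sequence: 10 steps (steps 2, 4, 5, 6, 7, 8, 9, 10, 11, 12, from 5‑bromo‑2‑methoxyphenol 3).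

**Steps most likely to fail**

Step 10. The push–pull alkyne may oligomerise or lose boron by adventitious protonation faster than it adds to the pyrone, the cycloaddition at the hindered alkyne may be slow, or regiocontrol may erode. The fallback gives up the cycloaddition, sets out from phenol 11 and returns at phenol 22. Nucleophilic aromatic substitution of 11 on commercial 3,5‑dibromo‑2‑fluorobenzaldehyde (K2CO3, DMAc, at or below 80 °C to avoid aryl migration between the oxygens) should give 3,5‑dibromo‑2‑[3,4,5‑tribromo‑2‑(2,4‑dibromophenoxy)phenoxy]benzaldehyde F1. Baeyer–Villiger oxidation with mCPBA in CH2Cl2, with migration of the oxygen‑substituted aryl group, should give 3,5‑dibromo‑2‑[3,4,5‑tribromo‑2‑(2,4‑dibromophenoxy)phenoxy]phenyl formate F2. Methanolysis (cat. K2CO3, MeOH, 0 °C) should then give 22, and the route resumes at step 12.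

Step 9. During the acid quench, protonation may occur at the boron‑bearing carbon (loss of boron) or at the ynol ether (hydration) instead of at isopropoxide, and deprotonation by the amide may be incomplete. The fallback sets out from alkyne 15 and returns at boronate 19. It replaces the lithiation and acid quench by a base‑free, acid‑free catalytic dehydrogenative C(sp)–H borylation of the terminal alkyne with pinacolborane (iridium pincer or carbene–copper catalyst, rt), which forms the C–B bond with loss of dihydrogen. This fallback makes no compound outside the list (F0).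

Step 8. tert‑Butoxide or tert‑butanol may add to the newly formed ynol ether, the terminal aryloxyacetylene may oligomerise under base, or base may trigger bromine migration on ring B. The fallback sets out from phenol 11 and returns at alkyne 15, and moves the elimination to a better leaving group and a neutral base. O‑Alkylation of 11 with bromoacetaldehyde diethyl acetal (K2CO3, DMF, 80 °C) should give 1,2,3‑tribromo‑5‑(2,2‑diethoxyethoxy)‑4‑(2,4‑dibromophenoxy)benzene F3. Acetal hydrolysis (aq. HCl, acetone) should give [3,4,5‑tribromo‑2‑(2,4‑dibromophenoxy)phenoxy]acetaldehyde F4. Nonafluorobutanesulfonyl fluoride with a phosphazene base (DMF, −20 °C → rt) should convert the aldehyde through 2‑[3,4,5‑tribromo‑2‑(2,4‑dibromophenoxy)phenoxy]ethenyl nonafluorobutanesulfonate F5 (not isolated) into 15 by elimination of nonaflate.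

Further compounds
F1 | step 10 | 3,5‑dibromo‑2‑[3,4,5‑tribromo‑2‑(2,4‑dibromophenoxy)phenoxy]benzaldehyde | O=Cc1cc(Br)cc(Br)c1Oc1cc(Br)c(Br)c(Br)c1Oc1ccc(Br)cc1Br
F2 | step 10 | 3,5‑dibromo‑2‑[3,4,5‑tribromo‑2‑(2,4‑dibromophenoxy)phenoxy]phenyl formate | O=COc1cc(Br)cc(Br)c1Oc1cc(Br)c(Br)c(Br)c1Oc1ccc(Br)cc1Br
F0 | step 9 | none | none
F3 | step 8 | 1,2,3‑tribromo‑5‑(2,2‑diethoxyethoxy)‑4‑(2,4‑dibromophenoxy)benzene | CCOC(COc1cc(Br)c(Br)c(Br)c1Oc1ccc(Br)cc1Br)OCC
F4 | step 8 | [3,4,5‑tribromo‑2‑(2,4‑dibromophenoxy)phenoxy]acetaldehyde | O=CCOc1cc(Br)c(Br)c(Br)c1Oc1ccc(Br)cc1Br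
F5 | step 8 | 2‑[3,4,5‑tribromo‑2‑(2,4‑dibromophenoxy)phenoxy]ethenyl nonafluorobutanesulfonate (not isolated) | FC(F)(F)C(F)(F)C(F)(F)C(F)(F)S(=O)(=O)OC=COc1cc(Br)c(Br)c(Br)c1Oc1ccc(Br)cc1Br
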